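All runs are simulated for substances that don't exist; noise was put on by code.

At 3.2 h the ash flask reads 0.345 M of substrate, against 0.369 M at 1.7 h. The alder flask, charged with target as well, stands at 0.342 M.

common to all: substrate 0.800 M

| run | coupling partner | target | time |
|---|---|---|---|
| ash | 2.40 M |  |  |
| alder | 2.40 M | 0.400 M |  |
| cedar | 0.600 M |  | 3.2 h |

| run | time / h | [substrate] / M |
|---|---|---|
| ash run | 0.13 | 0.691 |
| ash run | 0.24 | 0.616 |
| ash run | 0.46 | 0.525 |
| ash run | 0.88 | 0.429 |
| ash run | 1.7 | 0.369 |
| ash run | 3.2 | 0.345 |
| alder run | 0.13 | 0.695 |
| alder run | 0.24 | 0.610 |
| alder run | 0.46 | 0.522 |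
| alder run | 0.88 | 0.425 |
| alder run | 1.7 | 0.369 |
| alder run | 3.2 | 0.342 |

(standard deviation of a reading: 0.004 M)

- substrate in the cedar run at 3.2 h, as a share of the substrate charged

- Overall: substrate + coupling partner -> target.
- Constant volume, constant temperature.
- Bound and free are read together.
- "The second partner" is coupling partner.

Counting one partner per substrate lost, the substrate lost in the ash flask by that reading matches 0.455 M of coupling partner, and 1.94 M of its charge is unmatched by that loss. These two amounts give the ratio 0.234. Call this ratio, substrate lost over charged partner unmatched by that loss, the split.

My own reckoning supposes that the whole partner charge has gone by 3.2 h in the ash and cedar flasks, the unmatched part in a side loss running with the square of c(coupling partner), while the draw on substrate does not depend on c(coupling partner). The ash and alder runs share one partner charge and read substrate, so they do not show these suppositions. The cedar charge is a quarter of the ash charge, so on these assumptions the split grows 16.0-fold to 3.74. Partner is the limiting reagent in cedar, with 0.600 M against 0.800 M of substrate. Sharing out the cedar partner charge in that split, between substrate and side loss, leaves 40.8% of the substrate by my reckoning.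

The forecast says 78%, with a range of 45% to 85%, on the ground that “The stall looks like catalyst dying with time”. My figure lies below that range.

The cedar flask keeps 56.2% of its substrate at 3.2 h, and its steps are these:

    substrate ⇌ intermediate + by-product (1.235 h⁻¹, 17.68 L mol⁻¹ h⁻¹)
    intermediate + coupling partner → target (16.02 L mol⁻¹ h⁻¹)
    2 coupling partner → lost reagent (4.680 L mol⁻¹ h⁻¹)
    2 coupling partner ⇌ idle reagent dimer, settled at all times (0.6850 L mol⁻¹)

A fit with the two partners resting in a complex met the readings with a root mean square residual of 1.1 scatter units and gave 20.4% for cedar. The cedar flask lost 0.351 M of substrate, which leaves 0.249 M of its partner charge unmatched by that loss, so its split is 1.41, not 3.74. The alder flask, with the ash partner charge, reads a split of 0.236 at 3.2 h, and the cedar split stands at 6.03 times the split read in the ash flask.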